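Atom labels: lactone O1, C2 (C=O), C3 (C–OH), C4 (CH), C5 (OCH2). Ring A is the guaiacyl ring on the C3 arm and ring B is the syringyl ring on the C4 arm.
Cuts, in retrosynthetic order: both phenol O–benzyl ethers; the lactone O1–C2 bond (C5 goes back to a CO2H, and C2 with the C3 oxygen go back into a pivalaldehyde dioxolanone); the bond between the CH2 on C4 and C1 of ring B (back to a plain C-methyl group and an aryl iodide); the C3–CH2 bond to ring A; the C4–CH3 bond, which leaves (S)-malate.
Enabling feature: the CH2 that carries ring B is β to C5. With C5 at the carboxylic acid level, the carboxylate O, C5, C4 and that carbon close a five-membered palladacycle, so an unactivated CH3 becomes the coupling partner. C3 is fully substituted, and its OH and the C2 carboxyl sit in the dioxolanone ring, so there is no other β-hydrogen and no second binding group.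
Forward order: C2–C5 chain from malate, methyl on C4, temporary dioxolanone ring, ring A arm on C3, ring B joined by C–H arylation, lactone ring closed last with loss of the acetal, then debenzylation.
Stereochemistry: C3 comes from (S)-malate, relayed through the cis tert-butyl acetal (self-regeneration of the stereocentre, net retention). C4 comes from the anti-selective Fráter–Seebach methylation. The key step touches neither centre.

Key step: step 8

Assumption: the target SMILES is read as (3S,4S), with the two arylmethyl arms trans on the lactone and the C3 hydroxyl cis to the C4 arm. Compounds 1, 6 and 10 are taken as commercial.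

Step 1
Reactants: 1 dimethyl (S)-malate
Product: 3 dimethyl (2S,3R)-2-hydroxy-3-methylbutanedioate, via dilithium alkoxide enolate 2 (not isolated)
Conditions: LiN(iPr)2 (2.2 equiv), THF, −78 to −20 °C; MeI, −78 to 0 °C; aq. HCl work-up
Reagents that add atoms: methyl iodide (CI)
Why: Fráter–Seebach alkylation, in which the lithium-chelated alkoxide enolate should be methylated on the face anti to the alkoxide-bearing stereocentre, setting the new centre as R (anti to the hydroxyl) while the carbinol centre stays S.

Step 2
Reactants: 3 dimethyl (2S,3R)-2-hydroxy-3-methylbutanedioate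
Product: 4 (2S,3R)-2-hydroxy-3-methylbutanedioic acid
Conditions: KOH, MeOH/H2O, 0 °C to rt; aq. HCl to pH 1, EtOAc extraction
Reagents that add atoms: potassium hydroxide ([K+].[OH-])
Why: Saponification of both methyl esters, mild enough that the carboxylates formed should resist enolisation and both stereocentres should be kept.

Step 3
Reactants: 4 (2S,3R)-2-hydroxy-3-methylbutanedioic acid
Product: 5 (2R)-2-[(2S,4S)-2-tert-butyl-5-oxo-1,3-dioxolan-4-yl]propanoic acid (tert-butyl cis to the side chain)
Conditions: t-BuCHO, p-TsOH (cat.), H2SO4 (cat.), pentane, reflux, Dean–Stark trap; recrystallisation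
Reagents that add atoms: pivalaldehyde (CC(C)(C)C=O)
Why: Acid-catalysed acetalisation with water removal, in which the α-hydroxy acid should close the five-membered dioxolanone rather than the six-membered dioxanone of the β-carboxyl, and thermodynamic control should place tert-butyl cis to the side chain so that the new acetal centre (S) is set by the malate carbinol centre.

Step 4
Reactants: 6 [4-(benzyloxy)-3-methoxyphenyl]methanol
Product: 7 1-(benzyloxy)-4-(bromomethyl)-2-methoxybenzene
Conditions: PBr3, Et2O, 0 °C; used without storage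
Reagents that add atoms: phosphorus tribromide (BrP(Br)Br)
Why: Bromination of a benzylic alcohol through its phosphite ester (SN2 displacement by bromide), a standard way to electron-rich benzyl bromides that leaves the aryl ethers alone.

Step 5
Reactants: 5 (2R)-2-[(2S,4S)-2-tert-butyl-5-oxo-1,3-dioxolan-4-yl]propanoic acid; 7 1-(benzyloxy)-4-(bromomethyl)-2-methoxybenzene
Product: 9 (2R)-2-{(2S,4S)-4-[4-(benzyloxy)-3-methoxybenzyl]-2-tert-butyl-5-oxo-1,3-dioxolan-4-yl}propanoic acid, via dilithium carboxylate enolate 8 (not isolated)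
Conditions: LiN(SiMe3)2 (2.2 equiv), THF, −78 °C; 7, −78 to −20 °C; aq. HCl work-up
Reagents that add atoms: none
Why: Alkylation of a chiral dioxolanone enolate (self-regeneration of stereocentres), in which the planar ring enolate should be attacked by the benzylic bromide anti to the tert-butyl group, on the face the hydrogen left, so that the quaternary centre forms with net retention (S) while the much less acidic α-CH of the carboxylate is not deprotonated.

Step 6
Reactants: 10 4-bromo-2,6-dimethoxyphenol
Product: 11 2-(benzyloxy)-5-bromo-1,3-dimethoxybenzene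
Conditions: BnBr, K2CO3, DMF, rt
Reagents that add atoms: benzyl bromide (BrCc1ccccc1)
Why: Williamson ether synthesis on the phenoxide, which masks the oxidisable phenol before the silver- and palladium-mediated coupling.

Step 7
Reactants: 11 2-(benzyloxy)-5-bromo-1,3-dimethoxybenzene
Product: 12 2-(benzyloxy)-5-iodo-1,3-dimethoxybenzene
Conditions: NaI, CuI (cat.), trans-N,N'-dimethylcyclohexane-1,2-diamine (cat.), 1,4-dioxane, 110 °C
Reagents that add atoms: sodium iodide ([Na+].[I-])
Why: Copper-catalysed aromatic Finkelstein halogen exchange, which supplies the aryl iodide needed for oxidative addition to a palladacycle without changing the ring substitution pattern.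

Step 8
Reactants: 9 (2R)-2-{(2S,4S)-4-[4-(benzyloxy)-3-methoxybenzyl]-2-tert-butyl-5-oxo-1,3-dioxolan-4-yl}propanoic acid; 12 2-(benzyloxy)-5-iodo-1,3-dimethoxybenzene
Product: 13 (2R)-3-[4-(benzyloxy)-3,5-dimethoxyphenyl]-2-{(2S,4S)-4-[4-(benzyloxy)-3-methoxybenzyl]-2-tert-butyl-5-oxo-1,3-dioxolan-4-yl}propanoic acid
Conditions: Pd(OAc)2 (10 mol %), N-acetyl-β-alanine (20 mol %), Ag2CO3, 12 (1.5 equiv), (CF3)2CHOH, 80 °C
Reagents that add atoms: none
Why: The carboxylate of 9 binds divalent palladium and, helped by the N-acyl amino acid ligand, one C–H bond of the adjacent methyl group is cleaved by concerted metalation–deprotonation to a five-membered palladacycle (Pd, carboxylate O, carboxyl C, the CH, the new CH2); oxidative addition of 12 gives tetravalent palladium, C–C reductive elimination forms the CH2–aryl bond, and Ag2CO3 takes up iodide and returns divalent palladium. The closest known reaction type is the ligand-enabled, carboxylate-directed β-C(sp3)–H arylation of α-branched aliphatic acids with aryl iodides. No ring of the product is closed (the palladacycle is transient) and no stereocentre is created; the three existing centres take no part, and the α-CH of a carboxylate should not enolise under carbonate at this temperature. The site selectivity that is needed is secured by the substrate: the methyl group holds the only β-hydrogens because the other β-carbon is the fully substituted dioxolanone carbon, the CH2 of ring A would need a six-membered and its ring CH an eight-membered palladacycle, and the second carboxyl and the hydroxyl are locked in the dioxolanone so that only one group can bind the metal. Mono-arylation is expected because the product offers only secondary β-C–H bonds, which free-acid direction activates far more slowly than methyl C–H bonds. The iodine of 12 is para to the protected phenol oxygen and has no ortho neighbour, so the substitution pattern of ring B is fixed by the reagent and oxidative addition is unhindered.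

Step 9
Reactants: 13 (2R)-3-[4-(benzyloxy)-3,5-dimethoxyphenyl]-2-{(2S,4S)-4-[4-(benzyloxy)-3-methoxybenzyl]-2-tert-butyl-5-oxo-1,3-dioxolan-4-yl}propanoic acid
Product: 15 (3S,4S)-3-[4-(benzyloxy)-3-methoxybenzyl]-4-[4-(benzyloxy)-3,5-dimethoxybenzyl]-3-hydroxydihydrofuran-2(3H)-one, via hydroxymethyl dioxolanone 14 (not isolated)
Conditions: BH3·SMe2, THF, 0 °C to rt; H2O quench; then p-TsOH (cat.), CH2Cl2, rt
Reagents that add atoms: none
Why: Chemoselective borane reduction of the free carboxylic acid through its acyloxyborane should spare the hindered dioxolanone carbonyl, after which acid drives a 5-exo-trig transacylation of the new primary alcohol onto that carbonyl, expelling pivalaldehyde, unveiling the tertiary hydroxyl and closing the lactone without touching either stereocentre.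

Step 10
Reactants: 15 (3S,4S)-3-[4-(benzyloxy)-3-methoxybenzyl]-4-[4-(benzyloxy)-3,5-dimethoxybenzyl]-3-hydroxydihydrofuran-2(3H)-one
Product: 16 (3S,4S)-3-hydroxy-3-(4-hydroxy-3-methoxybenzyl)-4-(4-hydroxy-3,5-dimethoxybenzyl)dihydrofuran-2(3H)-one (target)
Conditions: H2 (1 atm), Pd/C, EtOAc/EtOH, rt
Reagents that add atoms: none
Why: Catalytic hydrogenolysis of the two aryl benzyl ethers, under which the lactone, the non-benzylic tertiary alcohol and the methyl ethers should be inert.

Compound list
1 | dimethyl (S)-malate, dimethyl (2S)-2-hydroxybutanedioate | COC(=O)C[C@H](O)C(=O)OC | starting material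
2 | dilithium alkoxide enolate of 1 (enolate oxygen cis to the carbinol carbon) | [Li+].[Li+].CO/C([O-])=C/[C@H]([O-])C(=O)OC | intermediate
3 | dimethyl (2S,3R)-2-hydroxy-3-methylbutanedioate | COC(=O)[C@@H](O)[C@@H](C)C(=O)OC | intermediate
4 | (2S,3R)-2-hydroxy-3-methylbutanedioic acid | OC(=O)[C@@H](O)[C@@H](C)C(=O)O | intermediate
5 | (2R)-2-[(2S,4S)-2-tert-butyl-5-oxo-1,3-dioxolan-4-yl]propanoic acid | CC(C)(C)[C@@H]1OC(=O)[C@@H](O1)[C@@H](C)C(=O)O | intermediate
6 | [4-(benzyloxy)-3-methoxyphenyl]methanol | COc1cc(CO)ccc1OCc1ccccc1 | starting material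
7 | 1-(benzyloxy)-4-(bromomethyl)-2-methoxybenzene | COc1cc(CBr)ccc1OCc1ccccc1 | intermediate
8 | dilithium carboxylate enolate of 5 | [Li+].[Li+].CC(C)(C)[C@@H]1OC([O-])=C(O1)[C@@H](C)C(=O)[O-] | intermediate
9 | (2R)-2-{(2S,4S)-4-[4-(benzyloxy)-3-methoxybenzyl]-2-tert-butyl-5-oxo-1,3-dioxolan-4-yl}propanoic acid | CC(C)(C)[C@@H]1OC(=O)[C@](O1)(Cc2ccc(OCc3ccccc3)c(OC)c2)[C@@H](C)C(=O)O | intermediate
10 | 4-bromo-2,6-dimethoxyphenol | COc1cc(Br)cc(OC)c1O | starting material
11 | 2-(benzyloxy)-5-bromo-1,3-dimethoxybenzene | COc1cc(Br)cc(OC)c1OCc1ccccc1 | intermediate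
12 | 2-(benzyloxy)-5-iodo-1,3-dimethoxybenzene | COc1cc(I)cc(OC)c1OCc1ccccc1 | intermediate
13 | (2R)-3-[4-(benzyloxy)-3,5-dimethoxyphenyl]-2-{(2S,4S)-4-[4-(benzyloxy)-3-methoxybenzyl]-2-tert-butyl-5-oxo-1,3-dioxolan-4-yl}propanoic acid | CC(C)(C)[C@@H]1OC(=O)[C@](O1)(Cc2ccc(OCc3ccccc3)c(OC)c2)[C@@H](Cc2cc(OC)c(OCc3ccccc3)c(OC)c2)C(=O)O | intermediate
14 | (2S,5S)-5-[4-(benzyloxy)-3-methoxybenzyl]-5-{(2S)-1-[4-(benzyloxy)-3,5-dimethoxyphenyl]-3-hydroxypropan-2-yl}-2-tert-butyl-1,3-dioxolan-4-one | CC(C)(C)[C@@H]1OC(=O)[C@](O1)(Cc2ccc(OCc3ccccc3)c(OC)c2)[C@@H](Cc2cc(OC)c(OCc3ccccc3)c(OC)c2)CO | intermediate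
15 | (3S,4S)-3-[4-(benzyloxy)-3-methoxybenzyl]-4-[4-(benzyloxy)-3,5-dimethoxybenzyl]-3-hydroxydihydrofuran-2(3H)-one | COc1cc(C[C@@]2(O)C(=O)OC[C@@H]2Cc2cc(OC)c(OCc3ccccc3)c(OC)c2)ccc1OCc1ccccc1 | intermediate
16 | (3S,4S)-3-hydroxy-3-(4-hydroxy-3-methoxybenzyl)-4-(4-hydroxy-3,5-dimethoxybenzyl)dihydrofuran-2(3H)-one | COc1cc(C[C@@]2(O)C(=O)OC[C@@H]2Cc2cc(OC)c(O)c(OC)c2)ccc1O | target

Total step count: 10. Longest linear sequence: 7 (steps 1, 2, 3, 5, 8, 9, 10).

Steps most likely to fail

Step 8. The C–H cleavage may be slow beside the fully substituted ring carbon. β-Hydride elimination from the palladacycle may compete. The neighbouring carboxylate may also open the dioxolanone in hot (CF3)2CHOH. The fallback sets out from 1 and comes back at 13. It brings in the ring B arm as a carbon electrophile before the acetal is made, so that no C–H activation is needed. Commercial 4-(benzyloxy)-3,5-dimethoxybenzaldehyde is reduced with NaBH4 to [4-(benzyloxy)-3,5-dimethoxyphenyl]methanol F1. PBr3 then gives 2-(benzyloxy)-5-(bromomethyl)-1,3-dimethoxybenzene F2. Fráter–Seebach alkylation of enolate 2 (from 1) with F2 gives dimethyl (2R,3S)-2-[4-(benzyloxy)-3,5-dimethoxybenzyl]-3-hydroxybutanedioate F3. Saponification gives (2R,3S)-2-[4-(benzyloxy)-3,5-dimethoxybenzyl]-3-hydroxybutanedioic acid F4. Acetalisation with pivalaldehyde gives (2R)-3-[4-(benzyloxy)-3,5-dimethoxyphenyl]-2-[(2S,4S)-2-tert-butyl-5-oxo-1,3-dioxolan-4-yl]propanoic acid F5. Treatment of F5 with LiN(SiMe3)2 and 7 as in step 5 gives 13.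

Step 5. SN2 capture at the congested enolate carbon may be sluggish, the proton may simply return on work-up, and facial selectivity may erode if the mixture has to be warmed. The fallback sets out from 5 and comes back at 9. It replaces substitution by carbonyl addition. Enolate 8 is added at −78 °C to commercial 4-(benzyloxy)-3-methoxybenzaldehyde, a smaller and more reactive electrophile, again anti to the tert-butyl group. This gives (2R)-2-{(2S,4R)-4-[[4-(benzyloxy)-3-methoxyphenyl](hydroxy)methyl]-2-tert-butyl-5-oxo-1,3-dioxolan-4-yl}propanoic acid F6, and either carbinol epimer serves. Ionic hydrogenation with Et3SiH and CF3CO2H in CH2Cl2 at 0 °C then removes the electron-rich benzylic hydroxyl and gives 9.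

Step 9. Borane may also attack the dioxolanone carbonyl, or the acyl transfer may stall. The fallback sets out from 13 and comes back at 14. The acid is activated with isobutyl chloroformate and N-methylmorpholine as the mixed isobutyl carbonic anhydride of 13 F7. This is reduced with NaBH4 in THF/H2O at 0 °C, a nucleophilic hydride attacking the most electrophilic acyl group. The product is 14, which lactonises as in step 9.

Further compounds
F1 | step 8 | [4-(benzyloxy)-3,5-dimethoxyphenyl]methanol | COc1cc(CO)cc(OC)c1OCc1ccccc1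
F2 | step 8 | 2-(benzyloxy)-5-(bromomethyl)-1,3-dimethoxybenzene | COc1cc(CBr)cc(OC)c1OCc1ccccc1
F3 | step 8 | dimethyl (2R,3S)-2-[4-(benzyloxy)-3,5-dimethoxybenzyl]-3-hydroxybutanedioate | COC(=O)[C@@H](O)[C@@H](Cc1cc(OC)c(OCc2ccccc2)c(OC)c1)C(=O)OC
F4 | step 8 | (2R,3S)-2-[4-(benzyloxy)-3,5-dimethoxybenzyl]-3-hydroxybutanedioic acid | OC(=O)[C@@H](O)[C@@H](Cc1cc(OC)c(OCc2ccccc2)c(OC)c1)C(=O)O
F5 | step 8 | (2R)-3-[4-(benzyloxy)-3,5-dimethoxyphenyl]-2-[(2S,4S)-2-tert-butyl-5-oxo-1,3-dioxolan-4-yl]propanoic acid | CC(C)(C)[C@@H]1OC(=O)[C@@H](O1)[C@@H](Cc2cc(OC)c(OCc3ccccc3)c(OC)c2)C(=O)O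
F6 | step 5 | (2R)-2-{(2S,4R)-4-[[4-(benzyloxy)-3-methoxyphenyl](hydroxy)methyl]-2-tert-butyl-5-oxo-1,3-dioxolan-4-yl}propanoic acid (carbinol centre undefined) | CC(C)(C)[C@@H]1OC(=O)[C@](O1)(C(O)c2ccc(OCc3ccccc3)c(OC)c2)[C@@H](C)C(=O)O
F7 | step 9 | mixed isobutyl carbonic anhydride of 13 | CC(C)(C)[C@@H]1OC(=O)[C@](O1)(Cc2ccc(OCc3ccccc3)c(OC)c2)[C@@H](Cc2cc(OC)c(OCc3ccccc3)c(OC)c2)C(=O)OC(=O)OCC(C)C
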